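A slow flask shows its rate. A flask given many lifetimes shows its charge. Each flask below must be placed between those two.

| flask | starting material | reagent | protic impurity | free catalyst | temperature | remark | time |
|---|---|---|---|---|---|---|---|
| Thursday's | 6.7 mM | 12 mM | 0.50 mM | 1 mM | 45 °C | run made earlier |  |
| Tuesday's | 15 mM | 12 mM | 0.50 mM | 1 mM | 75 °C | run made earlier |  |
| Wednesday's | 10 mM | 12 mM | 0.50 mM | 2 mM | 45 °C | run made earlier |  |
| theta | 10 mM | 12.0 mM | 0.500 mM | 1.0 mM |  | at 50 °C until 15 min, from then on at 100 °C | 20 min |
| gamma | 10 mM | 12.0 mM | 0.500 mM | 1.0 mM | 75 °C |  | 20 min |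
| epsilon | 10 mM | 12.0 mM | 0.500 mM | 1.0 mM | 100 °C |  | 20 min |
| delta | 10 mM | 12.0 mM | 0.500 mM | 1.0 mM | 50 °C |  | 20 min |

| run | time / min | target / % | starting material / % |
|---|---|---|---|
| Thursday's | 6.00 | 5 | 87 |
| Thursday's | 8.00 | 10 | 80 |
| Thursday's | 12.0 | 12 | 78 |
| Thursday's | 20.0 | 24 | 67 |
| Thursday's | 25.0 | 27 | 64 |
| Thursday's | 40.0 | 40 | 49 |
| Thursday's | 60.0 | 56 | 38 |
| Tuesday's | 1.33 | 6 | 88 |
| Tuesday's | 2.00 | 15 | 85 |
| Tuesday's | 3.00 | 19 | 75 |
| Tuesday's | 5.00 | 29 | 62 |
| Tuesday's | 6.00 | 33 | 61 |
| Tuesday's | 10.0 | 47 | 45 |
| Tuesday's | 15.0 | 58 | 32 |
| Wednesday's | 12.0 | 24 | 65 |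
| Wednesday's | 25.0 | 43 | 46 |
| Wednesday's | 40.0 | 61 | 29 |
| Wednesday's | 50.0 | 66 | 20 |
| Wednesday's | 60.0 | 78 | 13 |

(readings scatter by 2 percentage points)

- a species is counted by the starting material in it: one spent catalyst counts as two
- amounts and yields of target count crystals too
- given per volume of solution although it is solid: crystals
- steps that have been proposed: crystals <-> target; reagent + catalyst intermediate B -> catalyst intermediate C; target + catalyst intermediate B -> spent catalyst; starting material + free catalyst -> catalyst intermediate A; starting material + protic impurity -> quenched substrate; catalyst intermediate A <-> catalyst intermediate B; catalyst intermediate C -> free catalyst + target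

1. the flask with the highest amount of target, in percent of the starting material charged ("all alike" if they lie within 1.5 percentage points) (theta / gamma / epsilon / delta / all alike)
2. final target, as a percentage of the starting material charged, in theta
3. final target, as a percentage of the starting material charged, in gamma
4. final target, as a percentage of the starting material charged, in epsilon
5. final target, as a percentage of the starting material charged, in delta

**What caps the target?** Two charges do. Each target takes one reagent, which allows 120 % of the starting material. The protic impurity eats starting material one to one, which leaves 95.0 %. The smaller of these two fractions I call the ceiling95.0 %: 95.0 % of the charge. The reagent is not the limiting reagent here.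

**Does the impurity really take its share?** Thursday's first reading misses 8.00 %, and that flask's impurity share is 7.46 %. With a scatter of 2 percentage points per reading, that fits.

**How fast is the approach?** Take the lifetime of the starting material from each last reading, first order. Thursday's run gives 62.0 min at 45 °C. Tuesday's gives 13.2 min at 75 °C. Wednesday's, with twice the catalyst, gives 29.4 min, about half of Thursday's.

Drawing ln(lifetime) straight through temperature gives 47.9 min at 50 °C. It gives 3.62 min at 100 °C, outside the readings.

**But the catalyst holds material too. Did you count that?** Wednesday's last reading leaves 4.00 % beyond the impurity share. These flasks carry half that catalyst share, so I take 2.00 % as held. I keep this out of the sum below, so my numbers may stand that much high.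

**Your numbers?** Target is the ceiling less what is left. The crossing is where the time passes the lifetime. Epsilon has 5.53 lifetimes and delta 0.418, so epsilon reads its ceiling and delta its rate. I reckon 94.6 % for epsilon, 73.1 % for gamma, 76.6 % for theta and 29.1 % for delta.

The forecast named epsilon and gave 72 % for theta, 68 % for gamma, 78 % for epsilon and 30 % for delta, adding: “Deactivation at 100 °C is the main uncertainty.”

The flasks give 80.2 % in theta, 79.1 % in gamma, 92.6 % in epsilon and 28.7 % in delta, so epsilon holds the most.

    crystals ⇌ target, rate k1*(cs1 - [target]) while solid is left; crystals form when [target] > cs1 (solubility = 4.40 mM, k = 0.00719 /s)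
    reagent + catalyst intermediate B → catalyst intermediate C (k = 2.21 /M/s, Ea = 52.0 kJ/mol)
    target + catalyst intermediate B → spent catalyst (k = 0.0531 /M/s, Ea = 45.0 kJ/mol)
    starting material + free catalyst → catalyst intermediate A (k = 0.496 /M/s, Ea = 58.0 kJ/mol)
    starting material + protic impurity → quenched substrate (k = 1.43 /M/s, Ea = 43.0 kJ/mol)
    catalyst intermediate A ⇌ catalyst intermediate B (K = 1.36, k = 0.0196 /s, Ea = 93.0 kJ/mol, ΔH = −15.0 kJ/mol)
    catalyst intermediate C → free catalyst + target (k = 0.805 /s, Ea = 73.0 kJ/mol)
    (constants at 50 °C)

Epsilon ends 2.4 points under its ceiling, and its spent catalyst, 11.8 % of the catalyst and counted two to one, comes to 2.36 % of the charge. In theta at 20.0 min, catalyst intermediate B goes on to catalyst intermediate C 39 times as fast as it goes to spent catalyst. The neighbour of theta with 0.706 equiv of reagent has reagent as its limiting reagent and a ceiling of 70.6 %. With 30.0 % of its starting material still left, that neighbour holds 61.3 % target.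

Readings and results were generated by integration with constants of no real substance; the scatter is artificial.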